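Ring C is cut on both sides of its O1–C2 unit, at C2–C3 and at O1–C8a, so that this unit becomes a formyl group delivered by ethyl formate. The feature exploited is the position of C4 between C3 and ring A: a temporary C4 ketone makes C3, benzylic to ring B, an enolate carbon and makes C8a, ortho to it, an SNAr site. The precursor is an open-chain 2-fluorodeoxybenzoin carrying both finished aryl rings. In one flask C3 is formylated and the new enolate oxygen displaces fluoride at C8a, closing ring C as an isoflavone. A transfer-hydrogenation cascade with dynamic kinetic resolution then sets C3 as R and removes the C4 oxygen.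

Key step: step 8

Remark: flavonoid numbering (O1, C2 to C8a, C1′ to C6′) is used throughout. C3 of the target is read as R (CIP order C2 > C1′ > C4 > H). Compounds 1, 2, 9, 11 and 14 are taken to be commercial.

Step 1
Reactants: 1 2-bromo-3-fluorophenol; 2 2-methylbut-3-en-2-ol
Product: 4 3-fluoro-2-(3-hydroxy-3-methylbutyl)phenol, via bis-boryl adduct 3 (not isolated)
Conditions: 2, 9-BBN-H (2.1 equiv), THF, 0 °C to rt; then 1, Pd(OAc)2 (cat.), SPhos, aq K3PO4, THF, 65 °C
Reagents that add atoms: none
Why: 9-BBN-H adds to the terminal carbon of the monosubstituted alkene (the second equivalent is taken up by the hydroxyl group), and the B-alkyl Suzuki–Miyaura coupling, with SPhos to cope with the doubly ortho-substituted bromide, joins this primary alkyl group to the future C8 without protection.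

Step 2
Reactants: 4 3-fluoro-2-(3-hydroxy-3-methylbutyl)phenol
Product: 5 1-fluoro-3-(methoxymethoxy)-2-[3-(methoxymethoxy)-3-methylbutyl]benzene
Conditions: NaH (2.5 equiv), MOMCl (2.5 equiv), THF/DMF, 0 °C to rt
Reagents that add atoms: chloromethyl methyl ether (MOMCl) COCCl
Why: Williamson-type O-alkylation of the phenoxide and the tertiary alkoxide masks O7 and, more importantly, the side-chain oxygen that could otherwise reach C8a through a six-membered ring in steps 7 and 8.

Step 3
Reactants: 5 1-fluoro-3-(methoxymethoxy)-2-[3-(methoxymethoxy)-3-methylbutyl]benzene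
Product: 6 1-bromo-2-fluoro-4-(methoxymethoxy)-3-[3-(methoxymethoxy)-3-methylbutyl]benzene
Conditions: NBS (1.05 equiv), MeCN, 0 °C to rt
Reagents that add atoms: N-bromosuccinimide (NBS) O=C1CCC(=O)N1Br
Why: electrophilic aromatic bromination with NBS in MeCN goes para to the strongest donor, the OMOM group, which is the free position next to fluorine (future C4a), with the ortho position as the only minor competitor.

Step 4
Reactants: 6 1-bromo-2-fluoro-4-(methoxymethoxy)-3-[3-(methoxymethoxy)-3-methylbutyl]benzene
Product: 8 1-{2-fluoro-4-(methoxymethoxy)-3-[3-(methoxymethoxy)-3-methylbutyl]phenyl}ethan-1-one, via aryllithium 7 (not isolated)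
Conditions: n-BuLi (1.05 equiv), THF, −78 °C; then MeC(O)N(OMe)Me, −78 to 0 °C; then H2O
Reagents that add atoms: N-methoxy-N-methylacetamide CC(=O)N(C)OC
Why: bromine–lithium exchange outruns deprotonation at −78 °C, where the ortho-fluoroaryllithium does not yet lose LiF, and Weinreb acylation stops at the ketone because the chelated tetrahedral adduct survives until the quench.

Step 5
Reactants: 9 4,6-dibromobenzene-1,3-diol
Product: 10 1,5-dibromo-2,4-bis(methoxymethoxy)benzene
Conditions: NaH (2.4 equiv), MOMCl (2.4 equiv), THF/DMF, 0 °C to rt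
Reagents that add atoms: chloromethyl methyl ether (MOMCl) COCCl
Why: double Williamson-type O-alkylation of the bis-phenoxide installs base-stable acetal protection on the future O2′ and O4′.

Step 6
Reactants: 10 1,5-dibromo-2,4-bis(methoxymethoxy)benzene; 11 4,4,5,5-tetramethyl-2-(3-methylbut-2-en-1-yl)-1,3,2-dioxaborolane (prenylboronic acid pinacol ester)
Product: 12 1-bromo-2,4-bis(methoxymethoxy)-5-(2-methylbut-3-en-2-yl)benzene
Conditions: 10 (2 equiv, excess recovered), 11 (1 equiv), Pd(OAc)2 (cat.), electron-poor biaryl monophosphine (JackiePhos), aq K3PO4, MeCN, 70 °C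
Reagents that add atoms: none
Why: in this ligand-controlled γ-selective Suzuki–Miyaura coupling of a 3,3-disubstituted allylboronate, SE2′ transmetalation places palladium on the tertiary carbon and the electron-poor bulky phosphine makes reductive elimination faster than allyl isomerisation, while the equivalence of the two C–Br bonds, the excess of 10 and the slower oxidative addition of the more electron-rich 12 favour single coupling.

Step 7
Reactants: 8 1-{2-fluoro-4-(methoxymethoxy)-3-[3-(methoxymethoxy)-3-methylbutyl]phenyl}ethan-1-one; 12 1-bromo-2,4-bis(methoxymethoxy)-5-(2-methylbut-3-en-2-yl)benzene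
Product: 13 2-[2,4-bis(methoxymethoxy)-5-(2-methylbut-3-en-2-yl)phenyl]-1-{2-fluoro-4-(methoxymethoxy)-3-[3-(methoxymethoxy)-3-methylbutyl]phenyl}ethan-1-one (the 2-fluorodeoxybenzoin)
Conditions: Pd2(dba)3 (cat.), XPhos, K3PO4, toluene, 90 °C
Reagents that add atoms: none
Why: in this palladium-catalysed α-arylation of an aryl methyl ketone the enolate of 8 couples with the arylpalladium bromide from 12 to form C3–C1′, and monoarylation is secured because the more acidic product is stored as its hindered enolate, K3PO4 being too poor a nucleophile to touch the C–F bond.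

Step 8
Reactants: 13 the 2-fluorodeoxybenzoin; 14 ethyl formate
Product: 16 3-[2,4-bis(methoxymethoxy)-5-(2-methylbut-3-en-2-yl)phenyl]-7-(methoxymethoxy)-8-[3-(methoxymethoxy)-3-methylbutyl]-4H-chromen-4-one (the isoflavone), via potassium formyl enolate 15 (not isolated)
Conditions: KOt-Bu (1.2 equiv), 14 (5 equiv), THF, 0 °C to rt; then DMF added, 90 °C (THF and excess 14 allowed to distil off), same flask
Reagents that add atoms: none
Why: KOt-Bu converts 13 into its C3 enolate (activated by the C4 carbonyl and ring B), which attacks ethyl formate in a crossed Claisen condensation and forms C2–C3, and loss of ethoxide and a proton leaves the stabilised potassium enolate 15, so that almost no strong base remains. After rotation about C3–C4 the formyl-derived oxygen adds to C8a, the Meisenheimer charge is taken up by the ortho C4 carbonyl, and loss of fluoride forms O1–C8a (SNAr addition–elimination). The closest known reaction types are the ethyl formate synthesis of isoflavones from deoxybenzoins and the base-mediated, metal-free cyclisation of 1-(2-haloaryl)-1,3-dicarbonyl enolates to chromones. The one ring closed is the six-membered pyranone ring C, formally 6-endo-trig with respect to the C8a=C4a bond that relays the charge, and closure is irreversible because fluoride leaves and a 4-pyranone results. No stereocentre is created, since C3 is trigonal in 16, and it is set in step 9. The step needs O-arylation rather than C-arylation and attack at C8a only: C-attack would need a four-membered ring, fluorine is the only leaving group on ring A, the 7-OMOM group is meta to C8a and does not feed electrons into it, and the side-chain oxygen that could compete for C8a is masked as its MOM ether.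

Step 9
Reactants: 16 the isoflavone
Product: 19 (3R)-3-[2,4-bis(methoxymethoxy)-5-(2-methylbut-3-en-2-yl)phenyl]-7-(methoxymethoxy)-8-[3-(methoxymethoxy)-3-methylbutyl]-3,4-dihydro-2H-chromene (the protected isoflavan), via racemic isoflavanone 17 (not isolated), via cis-isoflavan-4-ol 18 (not isolated)
Conditions: RuCl[(R,R)-TsDPEN](p-cymene) (5 mol %), HCO2H/Et3N (5:2), EtOAc, 60 °C
Reagents that add atoms: none
Why: in this Noyori–Ikariya asymmetric transfer hydrogenation run as a cascade the ruthenium hydride first adds 1,4 to the chromone to give the configurationally labile 17, the (R,R)-catalyst then reduces only its 3R enantiomer from the face anti to ring B while Et3N keeps racemising C3 (dynamic kinetic resolution, giving cis-(3R,4R)-18), and in the formic acid medium the C4 hydroxyl, para to O7, ionises and the cation takes up a third hydride, which leaves C3 as R and spares the isolated vinyl group that this outer-sphere hydride does not touch.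

Step 10
Reactants: 19 the protected isoflavan
Product: 20 4-[(3R)-7-hydroxy-8-(3-hydroxy-3-methylbutyl)-3,4-dihydro-2H-chromen-3-yl]-6-(2-methylbut-3-en-2-yl)benzene-1,3-diol (target)
Conditions: ZnBr2, n-PrSH, CH2Cl2, 0 °C to rt
Reagents that add atoms: none
Why: in this Lewis acid-assisted thiolysis of MOM acetals ZnBr2 activates each acetal and n-PrSH captures the methoxymethyl cation, a method that serves phenolic and tertiary alkyl MOM ethers alike, does not touch C3, and avoids the protic acid that could cyclise either ortho side chain onto its neighbouring phenol.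

Compound list
1 | 2-bromo-3-fluorophenol | Oc1cccc(F)c1Br | starting material
2 | 2-methylbut-3-en-2-ol | C=CC(C)(C)O | starting material
3 | 9-[3-(9-borabicyclo[3.3.1]nonan-9-yloxy)-3-methylbutyl]-9-borabicyclo[3.3.1]nonane | CC(C)(CCB1C2CCCC1CCC2)OB1C2CCCC1CCC2 | intermediate
4 | 3-fluoro-2-(3-hydroxy-3-methylbutyl)phenol | CC(C)(O)CCc1c(O)cccc1F | intermediate
5 | 1-fluoro-3-(methoxymethoxy)-2-[3-(methoxymethoxy)-3-methylbutyl]benzene | COCOc1cccc(F)c1CCC(C)(C)OCOC | intermediate
6 | 1-bromo-2-fluoro-4-(methoxymethoxy)-3-[3-(methoxymethoxy)-3-methylbutyl]benzene | COCOc1ccc(Br)c(F)c1CCC(C)(C)OCOC | intermediate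
7 | {2-fluoro-4-(methoxymethoxy)-3-[3-(methoxymethoxy)-3-methylbutyl]phenyl}lithium | [Li]c1ccc(OCOC)c(CCC(C)(C)OCOC)c1F | intermediate
8 | 1-{2-fluoro-4-(methoxymethoxy)-3-[3-(methoxymethoxy)-3-methylbutyl]phenyl}ethan-1-one | CC(=O)c1ccc(OCOC)c(CCC(C)(C)OCOC)c1F | intermediate
9 | 4,6-dibromobenzene-1,3-diol | Oc1cc(O)c(Br)cc1Br | starting material
10 | 1,5-dibromo-2,4-bis(methoxymethoxy)benzene | COCOc1cc(OCOC)c(Br)cc1Br | intermediate
11 | 4,4,5,5-tetramethyl-2-(3-methylbut-2-en-1-yl)-1,3,2-dioxaborolane | CC(C)=CCB1OC(C)(C)C(C)(C)O1 | starting material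
12 | 1-bromo-2,4-bis(methoxymethoxy)-5-(2-methylbut-3-en-2-yl)benzene | C=CC(C)(C)c1cc(Br)c(OCOC)cc1OCOC | intermediate
13 | 2-[2,4-bis(methoxymethoxy)-5-(2-methylbut-3-en-2-yl)phenyl]-1-{2-fluoro-4-(methoxymethoxy)-3-[3-(methoxymethoxy)-3-methylbutyl]phenyl}ethan-1-one | C=CC(C)(C)c1cc(CC(=O)c2ccc(OCOC)c(CCC(C)(C)OCOC)c2F)c(OCOC)cc1OCOC | intermediate
14 | ethyl formate | CCOC=O | starting material
15 | potassium enolate of the α-formyl derivative of 13 (potassium 2-aryl-3-aryl′-3-oxoprop-1-en-1-olate, geometry mobile) | [K+].[O-]C=C(C(=O)c1ccc(OCOC)c(CCC(C)(C)OCOC)c1F)c1cc(C(C)(C)C=C)c(OCOC)cc1OCOC | intermediate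
16 | 3-[2,4-bis(methoxymethoxy)-5-(2-methylbut-3-en-2-yl)phenyl]-7-(methoxymethoxy)-8-[3-(methoxymethoxy)-3-methylbutyl]-4H-chromen-4-one | C=CC(C)(C)c1cc(-c2coc3c(CCC(C)(C)OCOC)c(OCOC)ccc3c2=O)c(OCOC)cc1OCOC | intermediate
17 | racemic 3-[2,4-bis(methoxymethoxy)-5-(2-methylbut-3-en-2-yl)phenyl]-7-(methoxymethoxy)-8-[3-(methoxymethoxy)-3-methylbutyl]-2,3-dihydro-4H-chromen-4-one | C=CC(C)(C)c1cc(C2COc3c(ccc(OCOC)c3CCC(C)(C)OCOC)C2=O)c(OCOC)cc1OCOC | intermediate
18 | (3R,4R)-3-[2,4-bis(methoxymethoxy)-5-(2-methylbut-3-en-2-yl)phenyl]-7-(methoxymethoxy)-8-[3-(methoxymethoxy)-3-methylbutyl]-3,4-dihydro-2H-chromen-4-ol (3-aryl and 4-OH cis) | C=CC(C)(C)c1cc([C@@H]2COc3c(ccc(OCOC)c3CCC(C)(C)OCOC)[C@@H]2O)c(OCOC)cc1OCOC | intermediate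
19 | (3R)-3-[2,4-bis(methoxymethoxy)-5-(2-methylbut-3-en-2-yl)phenyl]-7-(methoxymethoxy)-8-[3-(methoxymethoxy)-3-methylbutyl]-3,4-dihydro-2H-chromene | C=CC(C)(C)c1cc([C@@H]2COc3c(ccc(OCOC)c3CCC(C)(C)OCOC)C2)c(OCOC)cc1OCOC | intermediate
20 | 4-[(3R)-7-hydroxy-8-(3-hydroxy-3-methylbutyl)-3,4-dihydro-2H-chromen-3-yl]-6-(2-methylbut-3-en-2-yl)benzene-1,3-diol | C=CC(C)(C)c1cc([C@@H]2COc3c(ccc(O)c3CCC(C)(C)O)C2)c(O)cc1O | target

Total step count: 10.
Longest linear sequence: 8 steps (1, 2, 3, 4, 7, 8, 9, 10).

Steps most likely to fail

Step 8. Addition–elimination at the ortho-alkylated C8a of an alkoxy-substituted ring may be slow for a stabilised enolate oxygen. Retro-Claisen deformylation or intermolecular attack of residual alkoxide could then overtake ring closure.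
- The fallback sets out from 13 and changes the one-carbon unit to formaldehyde.
- Paraformaldehyde and Cs2CO3 in DMSO at 60 to 80 °C should hydroxymethylate C3 to the racemic 3-hydroxy-1,2-diarylpropan-1-one F1.
- The primary alkoxide of this ketone is a far stronger nucleophile, and it acts on a ketone that is still neutral. It should close onto C8a in the same flask.
- This gives the racemic isoflavanone 17, now isolated, so the fallback comes back to the route at 17. Compound 17 is then submitted to the conditions of step 9.

Step 9. The cascade may stall at the alcohol stage. The C4 cation may also be diverted by participation of the 2′-oxygen or by loss of the C3 proton, which would erode the configurational purity.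
- The fallback sets out from 16. The same transfer hydrogenation is run at room temperature and stopped at alcohol 18, which is isolated.
- NaH, CS2 and MeI in THF convert it into the O-[(3R,4R)-isoflavan-4-yl] S-methyl xanthate F2.
- Bu3SnH and AIBN in toluene at 80 °C then remove the oxygen by Barton–McCombie radical deoxygenation, which avoids any cation next to C3.
- The fallback comes back to the route at 19.

Step 6. Allyl isomerisation on palladium before reductive elimination would lead to linear coupling, and a second coupling at the remaining C–Br bond would lower the material balance.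
- The fallback sets out from 10.
- Palladium-catalysed α-arylation of isobutyraldehyde (Pd(OAc)2, rac-BINAP, Cs2CO3, dioxane, 80 °C, 10 in excess) gives 2-[5-bromo-2,4-bis(methoxymethoxy)phenyl]-2-methylpropanal F3, in which the quaternary benzylic carbon is fixed by construction.
- Wittig methylenation (Ph3PCH3Br, KOt-Bu, THF, 0 °C) converts the aldehyde into the vinyl group.
- The fallback comes back to the route at 12.

Further compounds
F1 | step 8 | racemic 2-[2,4-bis(methoxymethoxy)-5-(2-methylbut-3-en-2-yl)phenyl]-1-{2-fluoro-4-(methoxymethoxy)-3-[3-(methoxymethoxy)-3-methylbutyl]phenyl}-3-hydroxypropan-1-one | C=CC(C)(C)c1cc(C(CO)C(=O)c2ccc(OCOC)c(CCC(C)(C)OCOC)c2F)c(OCOC)cc1OCOC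
F2 | step 9 | O-{(3R,4R)-3-[2,4-bis(methoxymethoxy)-5-(2-methylbut-3-en-2-yl)phenyl]-7-(methoxymethoxy)-8-[3-(methoxymethoxy)-3-methylbutyl]-3,4-dihydro-2H-chromen-4-yl} S-methyl carbonodithioate | C=CC(C)(C)c1cc([C@@H]2COc3c(ccc(OCOC)c3CCC(C)(C)OCOC)[C@@H]2OC(=S)SC)c(OCOC)cc1OCOC
F3 | step 6 | 2-[5-bromo-2,4-bis(methoxymethoxy)phenyl]-2-methylpropanal | O=CC(C)(C)c1cc(Br)c(OCOC)cc1OCOC
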